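**Plan**
- Cuts, in retrosynthetic order: the O‑benzyl bond, the C5′–CH2 bond of the keto chain, the C3 alcohol back to the ketone, then C5–C6 and C9–C10 of ring B together. Behind that come the C7–C8 aryl bond and the naphthalene substituents.
- Enabling feature: ring B (C5–C6–C7–C8–C9–C10) is a tetralin ring whose C6 carries the furan oxygen. C6–C7–C8–C9 can therefore act as a four‑atom cation/arene unit (C6 as aryloxycarbenium carbon, C9 as arene nucleophile), and ring A only has to supply its C5=C10 double bond.
- Forward order: decorate the naphthalene (Me, iPr, CHO, Br), form the nitroalkene, attach ring C at C7, close the furan ring as a lactol and acetylate it. One annulation then closes ring B and brings in ring A. Ketone reduction, side‑chain coupling and debenzylation follow.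
- Stereochemistry: C7 comes from a Rh/chiral‑diene conjugate arylation. C6, C5 and C10 are relayed from C7 in the annulation. C3 comes from substrate‑controlled hydride delivery.

Key step: step 15

Numbering used: abietane numbers C1–C20 for the diterpenoid half; primed naphthalene numbers for the other half (C1′ iPr, C2′ O, C3′ bonded to C7, C5′ side chain, C6′ Me).
Assumption: for each chiral catalyst the antipode that gives the drawn configuration is used, and its sense is confirmed on a model substrate first.

Step 1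
Reactants: 1 6-bromonaphthalen-2-ol
Product: 2 6-bromo-2-(methoxymethoxy)naphthalene
Conditions: NaH, MOMCl, THF, 0 °C to rt
Reagents that add atoms: chloromethyl methyl ether, COCCl
Why: Williamson O‑alkylation of the naphthoxide; the MOM ether later directs lithiation to C3′ and is removable with acid.

Step 2
Reactants: 2 6-bromo-2-(methoxymethoxy)naphthalene
Product: 3 2-(methoxymethoxy)-6-methylnaphthalene
Conditions: MeZnCl, Pd(dppf)Cl2 (2 mol %), THF, 50 °C
Reagents that add atoms: methylzinc chloride, C[Zn]Cl
Why: Negishi coupling of an unhindered aryl bromide with a methylzinc reagent, which leaves the acetal untouched.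

Step 3
Reactants: 3 2-(methoxymethoxy)-6-methylnaphthalene
Product: 4 1-bromo-2-(methoxymethoxy)-6-methylnaphthalene
Conditions: NBS, MeCN, 0 °C
Reagents that add atoms: N-bromosuccinimide, O=C1CCC(=O)N1Br
Why: Electrophilic bromination of a 2‑alkoxynaphthalene goes to the α‑position C1′ next to the oxygen.

Step 4
Reactants: 4 1-bromo-2-(methoxymethoxy)-6-methylnaphthalene
Product: 5 1-isopropyl-2-(methoxymethoxy)-6-methylnaphthalene
Conditions: iPrZnBr, Pd(OAc)2 (2 mol %), CPhos (4 mol %), THF–toluene, rt
Reagents that add atoms: isopropylzinc bromide, CC(C)[Zn]Br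
Why: Negishi coupling of a secondary alkylzinc halide, in which the biaryl phosphine makes reductive elimination faster than β‑hydride elimination/re‑insertion so that the branched group is retained.

Step 5
Reactants: 5 1-isopropyl-2-(methoxymethoxy)-6-methylnaphthalene
Product: 7 4-isopropyl-3-(methoxymethoxy)-7-methylnaphthalene-2-carbaldehyde, via C3′-lithiated naphthalene 6 (not isolated)
Conditions: n-BuLi, TMEDA, Et2O, 0 °C to rt; DMF, −78 °C to rt; H2O
Reagents that add atoms: N,N-dimethylformamide, CN(C)C=O
Why: Directed ortho‑metalation: with C1′ blocked, the OMOM group steers n‑BuLi to C3′, and the aryllithium is formylated with DMF.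

Step 6
Reactants: 7 4-isopropyl-3-(methoxymethoxy)-7-methylnaphthalene-2-carbaldehyde
Product: 8 8-bromo-4-isopropyl-3-(methoxymethoxy)-7-methylnaphthalene-2-carbaldehyde
Conditions: NBS, MeCN, 40 °C, dark
Reagents that add atoms: N-bromosuccinimide, O=C1CCC(=O)N1Br
Why: Electrophilic aromatic bromination: the oxygenated ring is fully blocked or deactivated by the formyl group and C8′ is shielded by the peri isopropyl group, so attack should go to C5′, the α‑position ortho to methyl (as in the C1 bromination of 2‑methylnaphthalene).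

Step 7
Reactants: 8 8-bromo-4-isopropyl-3-(methoxymethoxy)-7-methylnaphthalene-2-carbaldehyde
Product: 9 5-bromo-1-isopropyl-2-(methoxymethoxy)-6-methyl-3-[(E)-2-nitroethenyl]naphthalene
Conditions: MeNO2 (solvent), NH4OAc (0.5 equiv), 95 °C
Reagents that add atoms: nitromethane, C[N+](=O)[O-]
Why: Henry condensation with dehydration in situ gives the conjugated, thermodynamically preferred (E)‑nitroalkene.

Step 8
Reactants: 10 2-isopropylphenol
Product: 11 4-bromo-2-isopropylphenol
Conditions: NBS, MeCN, 0 °C
Reagents that add atoms: N-bromosuccinimide, O=C1CCC(=O)N1Br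
Why: Electrophilic bromination of a phenol, para‑selective under these mild polar conditions.

Step 9
Reactants: 11 4-bromo-2-isopropylphenol
Product: 12 1-(benzyloxy)-4-bromo-2-isopropylbenzene
Conditions: BnBr, K2CO3, DMF, rt
Reagents that add atoms: benzyl bromide, BrCc1ccccc1
Why: Williamson benzylation; the benzyl ether tolerates organolithium, Rh(I), protic acid and cold Lewis acid, and leaves last by hydrogenolysis.

Step 10
Reactants: 12 1-(benzyloxy)-4-bromo-2-isopropylbenzene
Product: 14 [4-(benzyloxy)-3-isopropylphenyl]boronic acid, via aryllithium 13 (not isolated)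
Conditions: n-BuLi, THF, −78 °C; B(OiPr)3, −78 °C to rt; 1 M HCl
Reagents that add atoms: triisopropyl borate, CC(C)OB(OC(C)C)OC(C)C; water, O
Why: Bromine–lithium exchange, borylation with a trialkyl borate and hydrolysis, the standard route to arylboronic acids.

Step 11
Reactants: 9 5-bromo-1-isopropyl-2-(methoxymethoxy)-6-methyl-3-[(E)-2-nitroethenyl]naphthalene; 14 [4-(benzyloxy)-3-isopropylphenyl]boronic acid
Product: 16 3-{(1R)-1-[4-(benzyloxy)-3-isopropylphenyl]-2-nitroethyl}-5-bromo-1-isopropyl-6-methylnaphthalen-2-ol, via MOM-protected nitroalkane 15 (not isolated)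
Conditions: [RhCl(C2H4)2]2 (2.5 mol %), C2-symmetric chiral bicyclo[2.2.2]octadiene (5.5 mol %), KOH (0.2 equiv), dioxane–H2O 10:1, 50 °C; then conc. HCl, MeOH, 50 °C
Reagents that add atoms: none
Why: Hayashi–Miyaura‑type Rh(I)/chiral‑diene conjugate arylation of a β‑aryl nitroalkene sets C7 as R by ligand‑controlled aryl transfer to the Re face of the β‑carbon and tolerates the aryl bromide; the methanolic HCl added afterwards cleaves the MOM acetal while C7, which is β to the nitro group, stays untouched.

Step 12
Reactants: 16 3-{(1R)-1-[4-(benzyloxy)-3-isopropylphenyl]-2-nitroethyl}-5-bromo-1-isopropyl-6-methylnaphthalen-2-ol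
Product: 18 (3R)-3-[4-(benzyloxy)-3-isopropylphenyl]-5-bromo-9-isopropyl-6-methyl-2,3-dihydronaphtho[2,3-b]furan-2-ol (both anomers), via disodium naphtholate-nitronate 17 (not isolated)
Conditions: NaOH (2.2 equiv), THF–H2O, 0 °C; inverse addition into 4 M H2SO4–THF, 0 °C, short contact
Reagents that add atoms: water, O
Why: Nef reaction: the nitronate is hydrolysed in cold strong acid (inverse addition avoids C‑protonation) and the aldehyde is trapped at once by the neighbouring naphthol as the five‑membered lactol, so C7, which nitronate formation does not touch, faces an enolisable carbonyl form only fleetingly.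

Step 13
Reactants: 18 (3R)-3-[4-(benzyloxy)-3-isopropylphenyl]-5-bromo-9-isopropyl-6-methyl-2,3-dihydronaphtho[2,3-b]furan-2-ol
Product: 19 (2S,3R)-3-[4-(benzyloxy)-3-isopropylphenyl]-5-bromo-9-isopropyl-6-methyl-2,3-dihydronaphtho[2,3-b]furan-2-yl acetate (trans anomer drawn)
Conditions: Ac2O, pyridine, CH2Cl2, 0 °C
Reagents that add atoms: acetic anhydride, CC(=O)OC(C)=O
Why: Cold O‑acetylation of the lactol hydroxyl gives the anomeric acetate, expected mainly trans to the C7 aryl group for steric reasons (this centre is erased in step 15), and it is the activating group best suited to ionisation at −78 °C.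

Step 14
Reactants: 20 4-methylcyclohex-2-en-1-one
Product: 22 2,2,4-trimethylcyclohex-3-en-1-one, via 2,4-dimethylcyclohex-3-en-1-one 21 (not isolated)
Conditions: t-BuOK (2.4 equiv), MeI (3 equiv), t-BuOH–THF, 0 °C to rt
Reagents that add atoms: iodomethane, CI
Why: Deconjugative α,α‑dimethylation: γ‑deprotonation gives the extended thermodynamic dienolate, which is methylated twice at the α‑carbon as in the classical 4,4‑dimethylation of steroidal 4‑en‑3‑ones; the stereocentre of 20 disappears.

Step 15
Reactants: 19 (2S,3R)-3-[4-(benzyloxy)-3-isopropylphenyl]-5-bromo-9-isopropyl-6-methyl-2,3-dihydronaphtho[2,3-b]furan-2-yl acetate; 22 2,2,4-trimethylcyclohex-3-en-1-one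
Product: 25 pentacyclic 3-ketone (12-O-benzyl; 5′-bromide; 5α-H 6α-O 7α-C3′ 10β-Me; 5R 6S 7R 10S), via aryloxycarbenium ion 23 (not isolated), via tertiary C10 cation 24 (not isolated)
Conditions: 22 (4 equiv), TMSOTf (0.3 equiv), CH2Cl2, −78 to −40 °C; cold aq. NaHCO3
Reagents that add atoms: none
Why: Proposed new method: TMSOTf strips the anomeric acetate at −78 °C (an acyloxy leaving group is used because only exocyclic ionisation then gives a stabilised cation) to form aryloxycarbenium ion 23, the C5=C10 alkene of 22 adds through its CH terminus C5 in the Markovnikov sense (bond C5–C6), and the tertiary C10 cation 24 is trapped by C9 of the C7 aryl group (bond C9–C10), the released proton turning TMSOAc into AcOH and regenerating TMSOTf. The closest known reaction types are the tandem Prins/Friedel–Crafts annulation of arylacetaldehyde‑derived oxocarbenium ions to tetralins and the Bogert–Cook cyclialkylation of 2‑(2‑arylethyl)‑1,3,3‑trimethylcyclohexyl cations used for abietanes; what is new is the intermolecular capture of a cyclic aryloxycarbenium ion by a neopentyl‑type trisubstituted alkene and the stereochemical relay. Ring B closes by a six‑membered intramolecular Friedel–Crafts alkylation through a chair‑like transition state. C6 is controlled by C7 because only the adduct with C5 on the same face as the C7 aryl group (small C8–C7–C6–C5 dihedral) can bring C9 to C10, whereas the sterically easier anti adduct has no ring‑closing exit and is expected to return by retro‑Prins fragmentation or reversible proton loss; C5 follows from the chair in which the C6–O bond is equatorial and H5/H6 are anti (the alternative puts O6 syn‑axial to the 4β‑ and 10β‑methyl groups), and C10 from anti addition across the alkene, which gives the trans A/B fusion with an axial methyl group. The step needs capture to outrun loss of H7 (aromatisation to the naphthofuran, which would also erase C7), and this is served by the low temperature, the absence of any base, the non‑nucleophilic triflate and the excess of cheap 22. Site selectivity on the arene (C9, not C14) is secured by the C13 isopropyl group, which blocks C14 and activates its para position C9.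

Step 16
Reactants: 25 pentacyclic 3-ketone
Product: 26 pentacyclic 3β-alcohol (12-O-benzyl; 5′-bromide; 3S 5R 6R 7R 10S)
Conditions: NaBH4, MeOH–THF, 0 °C
Reagents that add atoms: none
Why: Substrate‑controlled borohydride reduction of a 4,4‑dimethyl‑3‑ketone in a trans‑decalin: the axial 4β‑ and 10β‑methyl groups cover the β face, so hydride comes from the α face and gives the equatorial 3β‑alcohol (3S).

Step 17
Reactants: 27 methyl isobutyrate
Product: 28 1-isopropylcyclopropan-1-ol
Conditions: EtMgBr (2.2 equiv), Ti(OiPr)4 (10 mol %), Et2O, 0 °C to rt; aq. work-up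
Reagents that add atoms: ethylmagnesium bromide, CC[Mg]Br
Why: Kulinkovich cyclopropanation of an ester through a titanacyclopropane generated from EtMgBr.

Step 18
Reactants: 26 pentacyclic 3β-alcohol; 28 1-isopropylcyclopropan-1-ol
Product: 29 12-O-benzyl ether of the target (C5′ 4-methyl-3-oxopentyl chain in place)
Conditions: 28 (1.5 equiv), Pd(OAc)2 (5 mol %), QPhos (10 mol %), Cs2CO3, toluene, 80 °C
Reagents that add atoms: none
Why: Palladium‑catalysed ring‑opening cross‑coupling of a tertiary cyclopropanol with an aryl bromide: β‑carbon elimination of the Pd(II) cyclopropoxide gives the ketone homoenolate, and the bulky ferrocenyl phosphine favours reductive elimination over β‑hydride elimination, with the hindered secondary alcohol and the benzyl ether as spectators.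

Step 19
Reactants: 29 12-O-benzyl ether of the target
Product: 30 CNP0584944.1 (target)
Conditions: H2 (1 atm), 10% Pd/C, EtOAc–EtOH, rt
Reagents that add atoms: none
Why: Hydrogenolysis of the benzyl aryl ether; the C6–O bond is not benzylic, and the ketone and the naphthalene are inert at 1 atm.

**Compound list**
1 | 6-bromonaphthalen-2-ol | Oc1ccc2cc(Br)ccc2c1 | starting material
2 | 6-bromo-2-(methoxymethoxy)naphthalene | COCOc1ccc2cc(Br)ccc2c1 | intermediate
3 | 2-(methoxymethoxy)-6-methylnaphthalene | COCOc1ccc2cc(C)ccc2c1 | intermediate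
4 | 1-bromo-2-(methoxymethoxy)-6-methylnaphthalene | COCOc1ccc2cc(C)ccc2c1Br | intermediate
5 | 1-isopropyl-2-(methoxymethoxy)-6-methylnaphthalene | COCOc1ccc2cc(C)ccc2c1C(C)C | intermediate
6 | [4-isopropyl-3-(methoxymethoxy)-7-methylnaphthalen-2-yl]lithium | COCOc1c([Li])cc2cc(C)ccc2c1C(C)C | intermediate
7 | 4-isopropyl-3-(methoxymethoxy)-7-methylnaphthalene-2-carbaldehyde | Cc1ccc2c(C(C)C)c(OCOC)c(C=O)cc2c1 | intermediate
8 | 8-bromo-4-isopropyl-3-(methoxymethoxy)-7-methylnaphthalene-2-carbaldehyde | Cc1ccc2c(C(C)C)c(OCOC)c(C=O)cc2c1Br | intermediate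
9 | 5-bromo-1-isopropyl-2-(methoxymethoxy)-6-methyl-3-[(E)-2-nitroethenyl]naphthalene | Cc1ccc2c(C(C)C)c(OCOC)c(/C=C/[N+](=O)[O-])cc2c1Br | intermediate
10 | 2-isopropylphenol | CC(C)c1ccccc1O | starting material
11 | 4-bromo-2-isopropylphenol | CC(C)c1cc(Br)ccc1O | intermediate
12 | 1-(benzyloxy)-4-bromo-2-isopropylbenzene | CC(C)c1cc(Br)ccc1OCc1ccccc1 | intermediate
13 | [4-(benzyloxy)-3-isopropylphenyl]lithium | CC(C)c1cc([Li])ccc1OCc1ccccc1 | intermediate
14 | [4-(benzyloxy)-3-isopropylphenyl]boronic acid | CC(C)c1cc(B(O)O)ccc1OCc1ccccc1 | intermediate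
15 | 3-{(1R)-1-[4-(benzyloxy)-3-isopropylphenyl]-2-nitroethyl}-5-bromo-1-isopropyl-2-(methoxymethoxy)-6-methylnaphthalene | Cc1ccc2c(C(C)C)c(OCOC)c(cc2c1Br)[C@@H](c1ccc(OCc2ccccc2)c(C(C)C)c1)C[N+](=O)[O-] | intermediate
16 | 3-{(1R)-1-[4-(benzyloxy)-3-isopropylphenyl]-2-nitroethyl}-5-bromo-1-isopropyl-6-methylnaphthalen-2-ol | Cc1ccc2c(C(C)C)c(O)c(cc2c1Br)[C@@H](c1ccc(OCc2ccccc2)c(C(C)C)c1)C[N+](=O)[O-] | intermediate
17 | disodium salt of 16 (naphtholate and nitronate) | Cc1ccc2c(C(C)C)c([O-])c(cc2c1Br)[C@@H](c1ccc(OCc2ccccc2)c(C(C)C)c1)C=[N+]([O-])[O-].[Na+].[Na+] | intermediate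
18 | (3R)-3-[4-(benzyloxy)-3-isopropylphenyl]-5-bromo-9-isopropyl-6-methyl-2,3-dihydronaphtho[2,3-b]furan-2-ol, both anomers (C2 undefined) | Cc1ccc2c(C(C)C)c3c(cc2c1Br)[C@@H](c1ccc(OCc2ccccc2)c(C(C)C)c1)C(O)O3 | intermediate
19 | (2S,3R)-3-[4-(benzyloxy)-3-isopropylphenyl]-5-bromo-9-isopropyl-6-methyl-2,3-dihydronaphtho[2,3-b]furan-2-yl acetate (trans anomer) | Cc1ccc2c(C(C)C)c3c(cc2c1Br)[C@@H](c1ccc(OCc2ccccc2)c(C(C)C)c1)[C@H](OC(C)=O)O3 | intermediate
20 | 4-methylcyclohex-2-en-1-one (racemic) | CC1CCC(=O)C=C1 | starting material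
21 | 2,4-dimethylcyclohex-3-en-1-one | CC1=CC(C)C(=O)CC1 | intermediate
22 | 2,2,4-trimethylcyclohex-3-en-1-one | CC1=CC(C)(C)C(=O)CC1 | intermediate
23 | (3R)-3-aryl-5-bromo-9-isopropyl-6-methyl-3H-naphtho[2,3-b]furan-1-ium triflate (C6 aryloxycarbenium ion) | Cc1ccc2c(C(C)C)c3c(cc2c1Br)[C@@H](c1ccc(OCc2ccccc2)c(C(C)C)c1)C=[O+]3.[O-]S(=O)(=O)C(F)(F)F | intermediate
24 | C10 tertiary cation triflate: 2,3-cis-dihydronaphthofuran carrying at C6 the 2,2,6-trimethyl-3-oxocyclohexyl unit bonded through C5, with C10 cationic (5R,6R,7R) | Cc1ccc2c(C(C)C)c3c(cc2c1Br)[C@@H](c1ccc(OCc2ccccc2)c(C(C)C)c1)[C@@H]([C@@H]1[C+](C)CCC(=O)C1(C)C)O3.[O-]S(=O)(=O)C(F)(F)F | intermediate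
25 | (5R,6S,7R,10S)-12-benzyloxyabieta-8,11,13-trien-3-one bridged at C6 (α-O) and C7 (α-C3′) by the 5′-bromo-1′-isopropyl-6′-methylnaphthalene-2′-oxy unit (cis-fused dihydronaphthofuran, trans A/B) | Cc1ccc2c(C(C)C)c3c(cc2c1Br)[C@H]1c2cc(C(C)C)c(OCc4ccccc4)cc2[C@@]2(C)CCC(=O)C(C)(C)[C@@H]2[C@H]1O3 | intermediate
26 | 3β-alcohol of 25 (3S,5R,6R,7R,10S) | Cc1ccc2c(C(C)C)c3c(cc2c1Br)[C@H]1c2cc(C(C)C)c(OCc4ccccc4)cc2[C@@]2(C)CC[C@H](O)C(C)(C)[C@@H]2[C@H]1O3 | intermediate
27 | methyl isobutyrate | COC(=O)C(C)C | starting material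
28 | 1-isopropylcyclopropan-1-ol | CC(C)C1(O)CC1 | intermediate
29 | 12-O-benzyl ether of the target (C5′ CH2CH2C(=O)iPr chain) | Cc1ccc2c(C(C)C)c3c(cc2c1CCC(=O)C(C)C)[C@H]1c2cc(C(C)C)c(OCc4ccccc4)cc2[C@@]2(C)CC[C@H](O)C(C)(C)[C@@H]2[C@H]1O3 | intermediate
30 | CNP0584944.1 (3S,5R,6R,7R,10S) | Cc1ccc2c(C(C)C)c3c(cc2c1CCC(=O)C(C)C)[C@H]1c2cc(C(C)C)c(O)cc2[C@@]2(C)CC[C@H](O)C(C)(C)[C@@H]2[C@H]1O3 | target

Total step count: 19. Longest linear sequence: 14 steps (1–7, 11–13, 15, 16, 18, 19).

**Steps most likely to fail**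

Step 15 (labelled step).
- What may go wrong: loss of H7 from the oxocarbenium ion (aromatisation, with loss of the C7 information) may outrun bimolecular capture by the hindered alkene. Addition anti to the aryl group may also drain material if it is not reversible.
- Fallback concept (known reactions only): rings A and B are closed together by an epoxide‑initiated cation–olefin–arene bicyclisation. The cis C6/C7 relation is fixed beforehand by a carbene C–H insertion.
- Entry and exit: it sets out from aldehyde 8 and bromide 12 (as its lithium reagent 13) and comes back at alcohol 26.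
- Up to the geranyl ether: reagent 13 is added to 8 (THF, −78 °C) to give the diaryl carbinol F1. Dess–Martin oxidation gives the diaryl ketone F2, and HCl/MeOH gives the hydroxy ketone F3. Geranyl bromide/K2CO3 then gives the geranyl ether F4, whose ten carbons map onto C6, C5, C10, C20, C1–C4, C18 and C19.
- C–H insertion: hydrazine gives the hydrazone F5 and MnO2 the diaryldiazomethane F6. A chiral dirhodium carboxylate (Rh2(PTAD)4) effects donor/donor carbene insertion into the allylic O–CH2 bond. This reaction type is established to give 2,3‑cis‑dihydrobenzofurans enantioselectively, and here it gives the cis‑dihydronaphthofuran F7.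
- Bicyclisation: Shi epoxidation of the distal, more electron‑rich trisubstituted alkene gives the (S)‑epoxide F8. MeAlCl2 (CH2Cl2, −78 °C) then triggers the chair–chair bicyclisation terminated at C9, which delivers 26 directly.

Step 12.
- What may go wrong: acid‑catalysed dehydration of the lactol and enolisation of its ring‑opened form may occur during the strongly acidic quench, with erosion at C7. C‑protonation of the nitronate would simply return starting material.
- Fallback (reductive, near neutral, through an isolable intermediate): it sets out from 16 and comes back at 18. SnCl2·2H2O/PhSH/Et3N reduces the primary nitro group to the aldoxime F9. Buffered aqueous TiCl3/NH4OAc (THF, pH about 6) reduces the N–O bond, and the imine hydrolyses to the aldehyde, which closes to lactol 18 without meeting strong acid or base.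

Step 18.
- What may go wrong: coupling at the hindered C5′–Br bond (ortho methyl, peri H4′) may be slow. β‑Hydride elimination of the palladium homoenolate and isomerisation of the cyclopropanol to the open ketone could then take over.
- Fallback (Heck reaction in place of homoenolate coupling): it sets out from 26 and comes back at 30. Bromide 26 reacts with 4‑methylpent‑1‑en‑3‑one (Pd(OAc)2, P(o‑tol)3, NaOAc, DMA, 110 °C) to give the aryl enone F10. H2 over Pd/C then saturates the enone C=C bond and cleaves the benzyl ether in one operation to give 30.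

**Further compounds**
F1 | step 15 | [8-bromo-4-isopropyl-3-(methoxymethoxy)-7-methylnaphthalen-2-yl][4-(benzyloxy)-3-isopropylphenyl]methanol (racemic) | Cc1ccc2c(C(C)C)c(OCOC)c(cc2c1Br)C(O)c1ccc(OCc2ccccc2)c(C(C)C)c1
F2 | step 15 | [8-bromo-4-isopropyl-3-(methoxymethoxy)-7-methylnaphthalen-2-yl][4-(benzyloxy)-3-isopropylphenyl]methanone | Cc1ccc2c(C(C)C)c(OCOC)c(cc2c1Br)C(=O)c1ccc(OCc2ccccc2)c(C(C)C)c1
F3 | step 15 | (8-bromo-3-hydroxy-4-isopropyl-7-methylnaphthalen-2-yl)[4-(benzyloxy)-3-isopropylphenyl]methanone | Cc1ccc2c(C(C)C)c(O)c(cc2c1Br)C(=O)c1ccc(OCc2ccccc2)c(C(C)C)c1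
F4 | step 15 | O-geranyl ether of F3 | Cc1ccc2c(C(C)C)c(OC/C=C(\C)CCC=C(C)C)c(cc2c1Br)C(=O)c1ccc(OCc2ccccc2)c(C(C)C)c1
F5 | step 15 | hydrazone of F4 | Cc1ccc2c(C(C)C)c(OC/C=C(\C)CCC=C(C)C)c(cc2c1Br)C(=NN)c1ccc(OCc2ccccc2)c(C(C)C)c1
F6 | step 15 | diaryldiazomethane from F5 | Cc1ccc2c(C(C)C)c(OC/C=C(\C)CCC=C(C)C)c(cc2c1Br)C(=[N+]=[N-])c1ccc(OCc2ccccc2)c(C(C)C)c1
F7 | step 15 | (2R,3R)-3-[4-(benzyloxy)-3-isopropylphenyl]-5-bromo-2-[(1E)-2,6-dimethylhepta-1,5-dien-1-yl]-9-isopropyl-6-methyl-2,3-dihydronaphtho[2,3-b]furan (2,3-cis) | Cc1ccc2c(C(C)C)c3c(cc2c1Br)[C@@H](c1ccc(OCc2ccccc2)c(C(C)C)c1)[C@@H](/C=C(\C)CCC=C(C)C)O3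
F8 | step 15 | (2R,3R)-2-{(1E)-4-[(2S)-3,3-dimethyloxiran-2-yl]-2-methylbut-1-en-1-yl} analogue of F7 | Cc1ccc2c(C(C)C)c3c(cc2c1Br)[C@@H](c1ccc(OCc2ccccc2)c(C(C)C)c1)[C@@H](/C=C(\C)CC[C@@H]1OC1(C)C)O3
F9 | step 12 | (2R)-2-[4-(benzyloxy)-3-isopropylphenyl]-2-(8-bromo-3-hydroxy-4-isopropyl-7-methylnaphthalen-2-yl)acetaldehyde oxime | Cc1ccc2c(C(C)C)c(O)c(cc2c1Br)[C@@H](c1ccc(OCc2ccccc2)c(C(C)C)c1)C=NO
F10 | step 18 | C5′ (E)-4-methyl-3-oxopent-1-enyl analogue of 29 | Cc1ccc2c(C(C)C)c3c(cc2c1/C=C/C(=O)C(C)C)[C@H]1c2cc(C(C)C)c(OCc4ccccc4)cc2[C@@]2(C)CC[C@H](O)C(C)(C)[C@@H]2[C@H]1O3
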